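## Retrosynthetic overview

1. Endgame: the acetate comes from the ring-B carbinol. The CH(CH3) centre comes from an exocyclic methylene group by hydroxyl-directed hydrogenation.
2. Key disconnection: two bonds are cut together. One is the Cα=Cβ double bond of the butenolide (ring A). The other is the σ-bond between the methyl-bearing carbon of the cyclooctene (ring B) and the neighbouring CH of the cyclopropane (ring C). This opens rings A and B and gives an open-chain α-phosphono ester. Its alcohol part is a hydroxymethyl cycloprop-2-enyl ketone and its far end is a 2-bromoallyl group.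
3. Enabling feature: Cβ of ring A carries ring C directly and Cα carries the rest of ring B. The lactone O–CH2 holds the ketone carbon and the phosphonate carbon in a 1,5 relation. The third carbon of ring C is an unsubstituted CH2, so ring C can be carried as a mirror-symmetric cyclopropene. Attack on either of its olefinic carbons gives an eight-membered ring.
4. Order of ring formation: ring C first (as a cyclopropene, from ethynyltrimethylsilane and ethyl diazoacetate). Rings A and B then form in one flask, and ring C is reduced to the cyclopropane in the same event.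
5. The chain comes from (R)-citronellic acid by Evans alkylation (side-chain-bearing ring carbon), Felkin–Anh 2-bromoallylation (carbinol), C-phosphorylation and ester formation with the chloromethyl ketone.

Key step: step 14

Remark on the chemistry: the phosphonate-bearing carbon is carried as a mixture of epimers and is written without configuration. It becomes sp2 in step 14.

## Route

Step 1
Reactants: 1 (R)-citronellic acid; 2 (4R)-4-benzyl-1,3-oxazolidin-2-one
Product: 4 (4R)-4-benzyl-3-[(3R)-3,7-dimethyloct-6-enoyl]-1,3-oxazolidin-2-one, via mixed pivalic anhydride 3 (not isolated)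
Conditions: PivCl, Et3N, THF, −20 °C; then 2, LiCl, −20 °C to rt
Reagents that add atoms: pivaloyl chloride, CC(C)(C)C(=O)Cl (atoms in 3 only)
Why: Mixed-anhydride N-acylation of an oxazolidinone (LiCl/Et3N variant) is mild and touches neither the existing stereocentre nor the trisubstituted alkene.

Step 2
Reactants: 4 N-citronelloyl oxazolidinone; 5 tert-butyl bromoacetate
Product: 6 tert-butyl (3R,4R)-3-{[(4R)-4-benzyl-2-oxo-1,3-oxazolidin-3-yl]carbonyl}-4,8-dimethylnon-7-enoate
Conditions: NaHMDS, THF, −78 °C; then 5, −78 to −40 °C
Reagents that add atoms: none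
Why: In this Evans asymmetric alkylation the chelated Z-sodium enolate is attacked by the reactive α-bromo ester on the face opposite to the benzyl group, which sets the future side-chain-bearing ring carbon (3R here).

Step 3
Reactants: 6 alkylated imide
Product: 7 tert-butyl (3R,4R)-3-(hydroxymethyl)-4,8-dimethylnon-7-enoate
Conditions: LiBH4, MeOH (1 equiv), Et2O, 0 °C
Reagents that add atoms: none
Why: Reductive removal of the Evans auxiliary with LiBH4 is chemoselective for the imide over the hindered tert-butyl ester and leaves both stereocentres untouched.

Step 4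
Reactants: 7 primary alcohol
Product: 8 tert-butyl (3R,4R)-3-formyl-4,8-dimethylnon-7-enoate
Conditions: Dess–Martin periodinane, pyridine, CH2Cl2, 0 °C to rt; used crude
Reagents that add atoms: none
Why: Buffered Dess–Martin oxidation gives the α-branched aldehyde without epimerisation and without the acid that would trigger an intramolecular carbonyl-ene reaction with the prenyl alkene.

Step 5
Reactants: 8 aldehyde; 9 2,3-dibromopropene
Product: 10 tert-butyl (3R,4R)-3-[(1R)-3-bromo-1-hydroxybut-3-en-1-yl]-4,8-dimethylnon-7-enoate
Conditions: In powder, THF–H2O, rt; chromatographic removal of the minor carbinol epimer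
Reagents that add atoms: none
Why: The Barbier-type 2-bromoallylation runs through an allylindium species under neutral aqueous conditions that should not start the ene cyclisation, and the new carbinol centre is set by Felkin–Anh control with the branched methylheptenyl group as the large substituent, which gives the 1R (anti) isomer.

Step 6
Reactants: 10 bromohomoallylic alcohol
Product: 11 tert-butyl (3R,4R)-3-[(1R)-3-bromo-1-(tert-butyldimethylsilyloxy)but-3-en-1-yl]-4,8-dimethylnon-7-enoate
Conditions: TBSOTf (1.2 equiv), 2,6-lutidine, CH2Cl2, −78 to −30 °C
Reagents that add atoms: tert-butyldimethylsilyl triflate, CC(C)(C)[Si](C)(C)OS(=O)(=O)C(F)(F)F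
Why: Silyl triflate silylation protects the hindered carbinol at low temperature, where the tert-butyl ester is not attacked, and so blocks γ-lactonisation in all later steps.

Step 7
Reactants: 11 silyl ether
Product: 13 tert-butyl (2RS,3R,4R)-3-[(1R)-3-bromo-1-(tert-butyldimethylsilyloxy)but-3-en-1-yl]-2-(diethoxyphosphoryl)-4,8-dimethylnon-7-enoate, via phosphonite ester 12 (not isolated)
Conditions: LDA (1.1 equiv), THF, −78 °C; ClP(OEt)2, −78 °C to rt; then 30% H2O2, 0 °C
Reagents that add atoms: diethyl chlorophosphite, CCOP(Cl)OCC; hydrogen peroxide, OO
Why: C-phosphorylation of an ester enolate with a chlorophosphite followed by oxidation at phosphorus is a known route to α-phosphono esters, and the new centre forms as an epimer mixture that is erased in step 14.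

Step 8
Reactants: 13 α-phosphono tert-butyl ester
Product: 15 (2RS,3R,4R)-3-[(1R)-3-bromo-1-(tert-butyldimethylsilyloxy)but-3-en-1-yl]-2-(diethoxyphosphoryl)-4,8-dimethylnon-7-enoic acid, via trimethylsilyl ester 14 (not isolated)
Conditions: TMSOTf, 2,6-lutidine, CH2Cl2, 0 °C to rt; then pH 4 buffer
Reagents that add atoms: trimethylsilyl triflate, C[Si](C)(C)OS(=O)(=O)C(F)(F)F (atoms in 14 only)
Why: Silyl-triflate-mediated cleavage of a tert-butyl ester under lutidine buffering spares the TBS ether, the ethyl phosphonate (triflate is not nucleophilic) and both alkenes.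

Step 9
Reactants: 16 ethynyltrimethylsilane; 17 ethyl diazoacetate
Product: 18 ethyl 2-(trimethylsilyl)cycloprop-2-ene-1-carboxylate (racemic)
Conditions: Rh2(OAc)4 (0.5 mol %), 16 (3 equiv), CH2Cl2, rt, slow addition of 17
Reagents that add atoms: none
Why: Rhodium-carbenoid [2+1] cyclopropenation of a terminal alkyne is the standard entry to cycloprop-2-ene carboxylates.

Step 10
Reactants: 18 silyl cyclopropene ester
Product: 19 cycloprop-2-ene-1-carboxylic acid (achiral)
Conditions: KOH, MeOH–H2O, 0 °C to rt; then 1 M HCl to pH 2, Et2O extraction, kept cold in solution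
Reagents that add atoms: potassium hydroxide, [K+].[OH-]
Why: Saponification is accompanied by protodesilylation of the vinylic C–Si bond of the strained ring and gives the mirror-symmetric parent acid.

Step 11
Reactants: 19 cyclopropene acid
Product: 21 N-methoxy-N-methylcycloprop-2-ene-1-carboxamide, via acyl imidazolide 20 (not isolated)
Conditions: CDI, CH2Cl2, 0 °C; then MeNH(OMe)·HCl, 0 °C to rt
Reagents that add atoms: N,O-dimethylhydroxylamine hydrochloride, CNOC.Cl; 1,1'-carbonyldiimidazole, O=C(n1ccnc1)n1ccnc1 (atoms in 20 only)
Why: Weinreb amide formation through the acyl imidazolide needs neither acid chloride nor heat, both of which the cyclopropene tolerates poorly.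

Step 12
Reactants: 21 Weinreb amide; 22 chloroiodomethane
Product: 23 2-chloro-1-(cycloprop-2-en-1-yl)ethan-1-one
Conditions: 22 (1.5 equiv), MeLi·LiBr (1.4 equiv, slow addition to the mixture), THF–Et2O, −78 °C; aq NH4Cl
Reagents that add atoms: none
Why: Chloromethyllithium made by fast iodine–lithium exchange in the presence of the Weinreb amide adds once, because the chelated tetrahedral adduct survives until the quench, and the exchange consumes MeLi before it can metalate the cyclopropene.

Step 13
Reactants: 15 phosphono acid; 23 chloromethyl ketone
Product: 24 2-(cycloprop-2-en-1-yl)-2-oxoethyl ester of acid 15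
Conditions: KHCO3, NaI (10 mol %), DMF, 0 °C to rt
Reagents that add atoms: none
Why: SN2 O-alkylation of a carboxylate with an α-halo ketone (Finkelstein-assisted) forms the ester tether under a base too weak to deprotonate the phosphonate.

Step 14
Reactants: 24 keto phosphonate
Product: 26 exo-methylene tricycle TBS ether (rings A B C complete), via cyclopropenyl butenolide 25 (not isolated)
Conditions: LiCl (10 equiv), i-Pr2NEt (10 equiv), Pd(OAc)2 (10 mol %), P(2-furyl)3 (30 mol %), MeCN (3 mM), 25 °C then 60 °C, HCO2H (1.5 equiv) in MeCN by syringe pump
Reagents that add atoms: none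
Why: Proposed new method: LiCl/i-Pr2NEt turns both phosphonate epimers of 24 into one lithium-chelated carbanion, which adds to the cyclopropenyl ketone five atoms away and collapses through the oxaphosphetane to butenolide 25 (intramolecular Horner–Wadsworth–Emmons olefination, 5-exo-trig closure of ring A); zerovalent palladium then inserts into the C–Br bond, the alkenylpalladium bromide adds syn across the strained C=C bond of the cyclopropene (8-exo-trig carbopalladation, closure of ring B), and the cyclopropylpalladium species, which has no syn β-hydrogen, is reduced by formate through decarboxylation and C–H reductive elimination. The closest known reaction types are the Masamune–Roush butenolide-forming intramolecular olefination and the reductive Heck reaction (formate-terminated hydroarylation or hydroalkenylation) of strained alkenes such as norbornenes and cyclopropenes; new are their merger in one flask, in which the same amine and chloride serve both events, and the eight-membered closure onto a cyclopropene. The first event enables the second, because the tetrasubstituted alkene of ring A locks the two arms cis on neighbouring sp2 carbons, and the release of cyclopropene strain lowers the barrier of the medium-ring insertion. The two new stereocentres are the cyclopropane CH groups: the tether allows attack only on the cyclopropene face syn to ring A, which enforces the cis ring fusion, and allylic 1,3-strain across the ring-A alkene keeps the C–H bonds of the side-chain-bearing carbon and of the cyclopropene sp3 carbon in the alkene plane, so that the arm with palladium lies on the face opposite to the methylheptenyl side chain and reaches only the olefinic carbon on that face, which leaves the cyclopropane CH2 syn to the side chain as the target requires. Site selectivity needs no control, since both olefinic carbons hang on the same sp3 carbon and either attack gives an eight-membered ring, and chemoselectivity over the tetrasubstituted butenolide alkene (5-exo insertion would build a quaternary centre) and the trisubstituted prenyl alkene follows from their poor binding to palladium. Insertion must outrun hydride capture of the alkenylpalladium species, which high dilution and slow addition of HCO2H should secure, because the cyclopropylpalladium intermediate can wait for the hydride.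

Step 15
Reactants: 26 tricyclic silyl ether
Product: 27 exo-methylene tricyclic alcohol
Conditions: HF·pyridine, THF, 0 °C to rt
Reagents that add atoms: none
Why: Fluoride-mediated desilylation under mildly acidic conditions frees the carbinol without touching the butenolide or the vinylcyclopropane, and translactonisation is blocked because it would need a bridgehead alkene.

Step 16
Reactants: 27 exo-methylene alcohol
Product: 28 deacetyl target (methyl-bearing carbon R)
Conditions: [Rh(nbd)(dppb)]BF4 (5 mol %), H2 (40 bar), CH2Cl2, rt
Reagents that add atoms: none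
Why: In this hydroxyl-directed homogeneous hydrogenation the cationic rhodium catalyst binds the homoallylic hydroxyl group and delivers H2 to the alkene face on which the oxygen sits, which is also the outer face of the bisected vinylcyclopropane, so the methyl group ends trans to the oxygen while the undirected tri- and tetrasubstituted alkenes should react far more slowly.

Step 17
Reactants: 28 tricyclic alcohol
Product: 29 target CNP0018922.1
Conditions: Ac2O, pyridine, DMAP (cat.), CH2Cl2, rt
Reagents that add atoms: acetic anhydride, CC(=O)OC(C)=O
Why: DMAP-catalysed acetylation esterifies the hindered secondary alcohol with retention and changes no other group.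

## Compound list

1 | (R)-citronellic acid, (3R)-3,7-dimethyloct-6-enoic acid | OC(=O)C[C@H](C)CCC=C(C)C | starting material
2 | (4R)-4-benzyl-1,3-oxazolidin-2-one | O=C1OC[C@@H](Cc2ccccc2)N1 | starting material
3 | (3R)-3,7-dimethyloct-6-enoic pivalic anhydride | CC(C)(C)C(=O)OC(=O)C[C@H](C)CCC=C(C)C | intermediate
4 | (4R)-4-benzyl-3-[(3R)-3,7-dimethyloct-6-enoyl]-1,3-oxazolidin-2-one | O=C1OC[C@@H](Cc2ccccc2)N1C(=O)C[C@H](C)CCC=C(C)C | intermediate
5 | tert-butyl bromoacetate | BrCC(=O)OC(C)(C)C | starting material
6 | tert-butyl (3R,4R)-3-{[(4R)-4-benzyl-2-oxo-1,3-oxazolidin-3-yl]carbonyl}-4,8-dimethylnon-7-enoate | O=C1OC[C@@H](Cc2ccccc2)N1C(=O)[C@H](CC(=O)OC(C)(C)C)[C@H](C)CCC=C(C)C | intermediate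
7 | tert-butyl (3R,4R)-3-(hydroxymethyl)-4,8-dimethylnon-7-enoate | OC[C@H](CC(=O)OC(C)(C)C)[C@H](C)CCC=C(C)C | intermediate
8 | tert-butyl (3R,4R)-3-formyl-4,8-dimethylnon-7-enoate | O=C[C@H](CC(=O)OC(C)(C)C)[C@H](C)CCC=C(C)C | intermediate
9 | 2,3-dibromopropene | BrCC(Br)=C | starting material
10 | tert-butyl (3R,4R)-3-[(1R)-3-bromo-1-hydroxybut-3-en-1-yl]-4,8-dimethylnon-7-enoate | O[C@@H]([C@H](CC(=O)OC(C)(C)C)[C@H](C)CCC=C(C)C)CC(Br)=C | intermediate
11 | tert-butyl (3R,4R)-3-[(1R)-3-bromo-1-(tert-butyldimethylsilyloxy)but-3-en-1-yl]-4,8-dimethylnon-7-enoate | CC(C)(C)[Si](C)(C)O[C@@H]([C@H](CC(=O)OC(C)(C)C)[C@H](C)CCC=C(C)C)CC(Br)=C | intermediate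
12 | 2-(diethoxyphosphanyl) derivative of 11 (2RS,3R,4R,1'R) | CC(C)(C)[Si](C)(C)O[C@@H]([C@H](C(C(=O)OC(C)(C)C)P(OCC)OCC)[C@H](C)CCC=C(C)C)CC(Br)=C | intermediate
13 | tert-butyl (2RS,3R,4R)-3-[(1R)-3-bromo-1-(tert-butyldimethylsilyloxy)but-3-en-1-yl]-2-(diethoxyphosphoryl)-4,8-dimethylnon-7-enoate | CC(C)(C)[Si](C)(C)O[C@@H]([C@H](C(C(=O)OC(C)(C)C)P(=O)(OCC)OCC)[C@H](C)CCC=C(C)C)CC(Br)=C | intermediate
14 | trimethylsilyl ester corresponding to 13 | CC(C)(C)[Si](C)(C)O[C@@H]([C@H](C(C(=O)O[Si](C)(C)C)P(=O)(OCC)OCC)[C@H](C)CCC=C(C)C)CC(Br)=C | intermediate
15 | (2RS,3R,4R)-3-[(1R)-3-bromo-1-(tert-butyldimethylsilyloxy)but-3-en-1-yl]-2-(diethoxyphosphoryl)-4,8-dimethylnon-7-enoic acid | CC(C)(C)[Si](C)(C)O[C@@H]([C@H](C(C(=O)O)P(=O)(OCC)OCC)[C@H](C)CCC=C(C)C)CC(Br)=C | intermediate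
16 | ethynyltrimethylsilane | C#C[Si](C)(C)C | starting material
17 | ethyl diazoacetate | CCOC(=O)C=[N+]=[N-] | starting material
18 | ethyl 2-(trimethylsilyl)cycloprop-2-ene-1-carboxylate (racemic) | CCOC(=O)C1C=C1[Si](C)(C)C | intermediate
19 | cycloprop-2-ene-1-carboxylic acid | OC(=O)C1C=C1 | intermediate
20 | (cycloprop-2-en-1-yl)(1H-imidazol-1-yl)methanone | O=C(C1C=C1)n1ccnc1 | intermediate
21 | N-methoxy-N-methylcycloprop-2-ene-1-carboxamide | CON(C)C(=O)C1C=C1 | intermediate
22 | chloroiodomethane | ClCI | starting material
23 | 2-chloro-1-(cycloprop-2-en-1-yl)ethan-1-one | ClCC(=O)C1C=C1 | intermediate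
24 | 2-(cycloprop-2-en-1-yl)-2-oxoethyl (2RS,3R,4R)-3-[(1R)-3-bromo-1-(tert-butyldimethylsilyloxy)but-3-en-1-yl]-2-(diethoxyphosphoryl)-4,8-dimethylnon-7-enoate | CC(C)(C)[Si](C)(C)O[C@@H]([C@H](C(C(=O)OCC(=O)C1C=C1)P(=O)(OCC)OCC)[C@H](C)CCC=C(C)C)CC(Br)=C | intermediate
25 | 3-[(4R,5S,6R)-2-bromo-4-(tert-butyldimethylsilyloxy)-6,10-dimethylundeca-1,9-dien-5-yl]-4-(cycloprop-2-en-1-yl)furan-2(5H)-one | CC(C)(C)[Si](C)(C)O[C@@H]([C@H](C1=C(C2C=C2)COC1=O)[C@H](C)CCC=C(C)C)CC(Br)=C | intermediate
26 | target skeleton with OTBS in place of OAc and C(=CH2) in place of CH(CH3); ring B from Cα: CH(side chain) S, CH(OTBS) R, CH2, C(=CH2), cyclopropane CH R, cyclopropane CH S, Cβ; cis-fused cyclopropane with its CH2 syn to OTBS and side chain; side-chain methine R | CC(C)(C)[Si](C)(C)O[C@@H]1CC(=C)[C@@H]2C[C@@H]2C2=C(C(=O)OC2)[C@@H]1[C@H](C)CCC=C(C)C | intermediate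
27 | free carbinol of 26 (same configuration) | O[C@@H]1CC(=C)[C@@H]2C[C@@H]2C2=C(C(=O)OC2)[C@@H]1[C@H](C)CCC=C(C)C | intermediate
28 | deacetyl target; CH(CH3) R with methyl trans to OH; neighbouring cyclopropane CH now S by priority change only | O[C@@H]1C[C@@H](C)[C@@H]2C[C@@H]2C2=C(C(=O)OC2)[C@@H]1[C@H](C)CCC=C(C)C | intermediate
29 | target CNP0018922.1; ring B from Cα: CH(side chain) S, CH(OAc) R, CH2, CH(CH3) R, cyclopropane CH S, cyclopropane CH S, Cβ; side-chain methine R | CC(=O)O[C@@H]1C[C@@H](C)[C@@H]2C[C@@H]2C2=C(C(=O)OC2)[C@@H]1[C@H](C)CCC=C(C)C | target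

## Step count and risks

Total step count: 17.
Longest linear sequence: 13 (steps 1–8 and 13–17).

**1. Step 14 (bears the label).**
- What may go wrong:
  - hydride capture of the alkenylpalladium species before the slow medium-ring insertion;
  - palladium-induced oligomerisation or ring opening of the unsubstituted cyclopropene;
  - poor discrimination between the two olefinic carbons.
- Fallback: it sets out from 24 and comes back at 26, and it splits the event into three known reactions.
  - The cyclopropene of 24 is hydroborated with pinacolborane under [Rh(cod)Cl]2/BINAP catalysis. This is a carbonyl-directed, enantiotopos-selective hydroboration of cyclopropenes. The ligand enantiomer is chosen so that boron goes cis to the acyl group and onto the carbon that will join ring B. The product is the cis-2-borylcyclopropyl ketone F1.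
  - LiCl/DBU in MeCN closes ring A by the same intramolecular olefination and gives the boryl butenolide F2.
  - A stereoretentive intramolecular Suzuki–Miyaura coupling of the cyclopropylboronate with the alkenyl bromide closes ring B to 26 (PdCl2(dppf), Cs2CO3, THF–H2O, high dilution).

**2. Step 16.**
- What may go wrong:
  - opening of the vinylcyclopropane by the cationic rhodium catalyst;
  - migration of the exocyclic alkene;
  - over-reduction of the prenyl alkene;
  - poor facial selectivity.
- Fallback: it sets out from 27 and comes back at 29, with the order of the last two operations inverted and no metal.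
  - Compound 27 is acetylated (Ac2O, pyridine, DMAP) to the exo-methylene acetate F3.
  - F3 is reduced with diimide generated from 2-nitrobenzenesulfonyl hydrazide and Et3N.
  - The concerted syn transfer of H2 cannot open the cyclopropane and prefers the 1,1-disubstituted alkene over the tri- and tetrasubstituted ones.
  - Facial control then rests on peripheral attack on the outer face of the bisected vinylcyclopropane, the side of the cyclopropane CH2, which leads to the same configuration.

**3. Step 5.**
- What may go wrong:
  - poor facial selectivity of the addition to the α-branched aldehyde;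
  - partial lactonisation of the γ-hydroxy ester.
- Fallback: it sets out from 8 and comes back at 10, and it replaces substrate control by reagent control.
  - The unseparated carbinol mixture from the Barbier reaction is oxidised with Dess–Martin periodinane to the β,γ-unsaturated ketone F4.
  - F4 is reduced by a Corey–Bakshi–Shibata reduction with the (S)-methyl oxazaborolidine and catecholborane in toluene at −78 °C. Catecholborane does not hydroborate the alkenes at this temperature.
  - The branched carbon acts as the large group, which gives the 1R carbinol 10.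

## Further compounds

F1 | step 14 | 2-oxo-2-[cis-2-(4,4,5,5-tetramethyl-1,3,2-dioxaborolan-2-yl)cyclopropyl]ethyl ester of acid 15 (boron on the carbon that joins ring B) | CC(C)(C)[Si](C)(C)O[C@@H]([C@H](C(C(=O)OCC(=O)[C@H]1C[C@H]1B2OC(C)(C)C(C)(C)O2)P(=O)(OCC)OCC)[C@H](C)CCC=C(C)C)CC(Br)=C
F2 | step 14 | analogue of 25 with a cis-2-(pinacolboryl)cyclopropyl group in place of the cyclopropenyl group | CC(C)(C)[Si](C)(C)O[C@@H]([C@H](C1=C(COC1=O)[C@H]2C[C@H]2B3OC(C)(C)C(C)(C)O3)[C@H](C)CCC=C(C)C)CC(Br)=C
F3 | step 16 | acetate of 27 (exo-methylene analogue of the target) | CC(=O)O[C@@H]1CC(=C)[C@@H]2C[C@@H]2C2=C(C(=O)OC2)[C@@H]1[C@H](C)CCC=C(C)C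
F4 | step 5 | tert-butyl (3R,4R)-3-(3-bromobut-3-enoyl)-4,8-dimethylnon-7-enoate | C=C(Br)CC(=O)[C@H](CC(=O)OC(C)(C)C)[C@H](C)CCC=C(C)C
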